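The route rests on disconnecting C2–C3 of the pentadecane chain, the bond from the carbinol carbon to the tridecyl CH2. C2 is a secondary carbinol flanked by two methylenes (benzylic C1 on the resorcinol-derived ring, and C3), too alike for reliable asymmetric reduction or carbonyl addition. A sparteine-mediated lithiation–borylation therefore builds it: the α-lithiated N,N-diisopropylcarbamate of 2-(3,5-dimethoxyphenyl)ethanol captures tridecylboronic pinacol ester, and a stereospecific 1,2-metallate shift forges C2–C3 while fixing the (S) centre, revealed by in-flask oxidation. The precursor is thus an achiral carbamate plus an alkylboronate; a final thiolate mono-demethylation of the symmetric dimethoxyarene unveils the phenol.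

Key step: step 3

Assumption: the target is the (2S)-alcohol (CIP order OH > CH2Ar > CH2-alkyl > H). Compounds 1 and 3, N,N-diisopropylcarbamoyl chloride, pinacolborane and (−)-sparteine are taken as catalogue chemicals. Ring positions are numbered with the side chain at C1.

Step 1
Reactants: 1 2-(3,5-dimethoxyphenyl)ethanol
Product: 2 2-(3,5-dimethoxyphenyl)ethyl N,N-diisopropylcarbamate
Conditions: iPr2NCOCl (1.2 equiv), Et3N (1.5 equiv), CH2Cl2, reflux, 24 h
Reagents that add atoms: N,N-diisopropylcarbamoyl chloride, CC(C)N(C(C)C)C(Cl)=O
Why: O-carbamoylation (acyl substitution) of the primary alcohol should proceed cleanly and installs the hindered carbamate that serves as directing group and leaving group in step 3.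

Step 2
Reactants: 3 1-tridecene
Product: 4 4,4,5,5-tetramethyl-2-tridecyl-1,3,2-dioxaborolane (tridecylboronic acid pinacol ester)
Conditions: HBpin (1.2 equiv), [Ir(cod)Cl]2 (1.5 mol%), dppm (3 mol%), CH2Cl2, rt
Reagents that add atoms: pinacolborane, CC1(C)OBOC1(C)C
Why: iridium-catalysed anti-Markovnikov hydroboration of a terminal alkene with pinacolborane should place boron at the terminal carbon; no stereocentre is formed.

Step 3
Reactants: 2 2-(3,5-dimethoxyphenyl)ethyl N,N-diisopropylcarbamate, 4 4,4,5,5-tetramethyl-2-tridecyl-1,3,2-dioxaborolane
Product: 8 (2S)-1-(3,5-dimethoxyphenyl)pentadecan-2-ol, via lithiated carbamate 5 (not isolated), via boronate complex 6 (not isolated), via secondary boronic ester 7 (not isolated)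
Conditions: s-BuLi (1.1 equiv), (−)-sparteine (1.1 equiv), Et2O, −78 °C, 5 h; 4 (1.3 equiv), −78 °C, 1 h; MgBr2·OEt2, −78 °C to reflux, 16 h; then 2 M NaOH, 30% H2O2, THF, 0 °C to rt
Reagents that add atoms: hydrogen peroxide, OO (the hydroxyl oxygen of 8); sec-butyllithium, [Li]C(C)CC (lithium of intermediates 5 and 6 only)
Why: s-BuLi/(−)-sparteine, pre-complexed to the carbamate carbonyl, should remove the pro-S hydrogen of the OCH2 group to give the configurationally stable (S)-organolithium 5, which boronic ester 4 traps with retention as boronate 6; on warming with MgBr2 the tridecyl group shifts from boron to carbon anti to the departing carbamate (inversion), forging the C2–C3 bond in 7, and alkaline peroxide then replaces boron by hydroxyl with retention to give the (2S)-alcohol. The closest known reaction type is the lithiation–borylation of primary alkyl carbamates (Hoppe lithiation followed by a Matteson-type 1,2-metallate rearrangement). No ring is closed. The one new stereocentre, C2, is set by the chiral diamine (reagent control) and carried through three stereospecific events, so it does not depend on any size difference between the ArCH2 and tridecyl arms. The step needs site-selective deprotonation at OCH2 rather than at the benzylic CH2 or at ring C4–H between the two methoxy groups; the carbonyl-directed five-membered transition state, the weakly coordinating Et2O medium at −78 °C and the near-stoichiometric base charge should secure this, and the hindered diisopropylamide resists attack at C=O. Since tridecyl is the only carbon ligand on boron, the migration is unambiguous.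

Step 4
Reactants: 8 (2S)-1-(3,5-dimethoxyphenyl)pentadecan-2-ol
Product: 9 (2S)-1-(3-hydroxy-5-methoxyphenyl)pentadecan-2-ol (3-[(2S)-2-hydroxypentadecyl]-5-methoxyphenol)
Conditions: NaSEt (4 equiv), DMF, 140 °C; then aq. NH4Cl
Reagents that add atoms: none
Why: thiolate SN2 O-demethylation of an aryl methyl ether, in which the two methoxy groups are constitutionally equivalent so either cleavage gives 9, the phenoxide formed should shut down a second cleavage, and C2, having no acidifying neighbour, is not touched.

Compound list
1 | 2-(3,5-dimethoxyphenyl)ethanol | COc1cc(CCO)cc(OC)c1 | starting material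
2 | 2-(3,5-dimethoxyphenyl)ethyl N,N-diisopropylcarbamate | COc1cc(CCOC(=O)N(C(C)C)C(C)C)cc(OC)c1 | intermediate
3 | 1-tridecene | CCCCCCCCCCCC=C | starting material
4 | 4,4,5,5-tetramethyl-2-tridecyl-1,3,2-dioxaborolane | CCCCCCCCCCCCCB1OC(C)(C)C(C)(C)O1 | intermediate
5 | (1S)-2-(3,5-dimethoxyphenyl)-1-lithioethyl N,N-diisopropylcarbamate (present as its (−)-sparteine complex) | [Li][C@@H](Cc1cc(OC)cc(OC)c1)OC(=O)N(C(C)C)C(C)C | intermediate (not isolated)
6 | lithium [(1S)-1-(diisopropylcarbamoyloxy)-2-(3,5-dimethoxyphenyl)ethyl](pinacolato)(tridecyl)borate | [Li+].CCCCCCCCCCCCC[B-]1(OC(C)(C)C(C)(C)O1)[C@@H](Cc1cc(OC)cc(OC)c1)OC(=O)N(C(C)C)C(C)C | intermediate (not isolated)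
7 | 2-[(2S)-1-(3,5-dimethoxyphenyl)pentadecan-2-yl]-4,4,5,5-tetramethyl-1,3,2-dioxaborolane | CCCCCCCCCCCCC[C@@H](Cc1cc(OC)cc(OC)c1)B1OC(C)(C)C(C)(C)O1 | intermediate (not isolated)
8 | (2S)-1-(3,5-dimethoxyphenyl)pentadecan-2-ol | CCCCCCCCCCCCC[C@H](O)Cc1cc(OC)cc(OC)c1 | intermediate
9 | (2S)-1-(3-hydroxy-5-methoxyphenyl)pentadecan-2-ol | CCCCCCCCCCCCC[C@H](O)Cc1cc(O)cc(OC)c1 | target

Total step count: 4. Longest linear sequence: 3 steps (1 → 2 → 8 → 9); step 2 is a one-step branch that feeds step 3.

Steps most likely to fail

Step 3. The base may deprotonate the ring at C4 between the two methoxy groups, or the benzylic CH2 (followed by loss of the carbamate), instead of the OCH2 group. The 1,2-migration of the primary alkyl group may also stall, or the organolithium may lose configurational integrity before it is trapped. Fallback, setting out from 1 and 3 and coming back at 8: Dess–Martin oxidation of 1 (CH2Cl2, NaHCO3, 0 °C) should give (3,5-dimethoxyphenyl)acetaldehyde F1, used at once. Hydroboration of 3 with Et2BH should give diethyl(tridecyl)borane F2, and boron–zinc exchange with Et2Zn (volatiles removed in vacuo) should give ditridecylzinc F3. Catalytic asymmetric addition of F3 to F1 then follows (Ti(OiPr)4, (1R,2R)-1,2-bis(trifluoromethanesulfonamido)cyclohexane 8 mol%, toluene, −20 °C). This ligand enantiomer is expected to deliver the alkyl group to the Si face. The addition forms the same C2–C3 bond under essentially non-basic conditions and should give 8.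

Step 4. The cleavage may stall before completion, or a second demethylation may set in under forcing conditions, leaving polar mixtures that are hard to separate. Fallback, setting out from 8 and coming back at 9: exhaustive demethylation with BBr3 (CH2Cl2, −78 to 0 °C, the carbinol carried as its borate) should give 5-[(2S)-2-hydroxypentadecyl]benzene-1,3-diol F4. Mono-O-methylation of this symmetric resorcinol (MeI 1.0 equiv, K2CO3, acetone, rt) should then give 9. The over-methylated material is 8 itself and, like unreacted F4, can be recycled.

Step 2. The catalyst may isomerise the alkene along the chain before borylation, or dehydrogenative borylation may compete, giving boronate mixtures that are hard to purify. Fallback, setting out from 3 and coming back at 4: uncatalysed hydroboration with catecholborane (neat, 100 °C) should give 2-tridecyl-1,3,2-benzodioxaborole F5, and transesterification with pinacol (Et2O, rt) should give 4.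

Further compounds
F1 | step 3 | (3,5-dimethoxyphenyl)acetaldehyde | COc1cc(CC=O)cc(OC)c1
F2 | step 3 | diethyl(tridecyl)borane | CCCCCCCCCCCCCB(CC)CC
F3 | step 3 | ditridecylzinc | CCCCCCCCCCCCC[Zn]CCCCCCCCCCCCC
F4 | step 4 | 5-[(2S)-2-hydroxypentadecyl]benzene-1,3-diol | CCCCCCCCCCCCC[C@H](O)Cc1cc(O)cc(O)c1
F5 | step 2 | 2-tridecyl-1,3,2-benzodioxaborole | CCCCCCCCCCCCCB1Oc2ccccc2O1
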